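**Plan** (carotenoid numbering; unprimed = acetylenic half, primed = diol half)
- Retrosynthesis: C10–C11 is cut last. In the same operation C11=C12–C13(CH3)=C14 is folded back into a 3-methylcyclopropene, which gives a C14 iodo-enyne and a C26 cyclopropenyl pentaene. Earlier cuts are C11'=C12', C13'=C14' and C15=C15' (Wittig), C7'=C8' (HWE), C6–C7 (Negishi alkynylation) and C9–CH3 (methylalumination).
- Enabling feature: C11, C12 and C13(CH3) can form a three-membered ring, with C14 as an sp3 CH2 that is allylic to the C15=C15'…C7'=C8' pentaene. This strained isomer of the methyl-branched diene has two equivalent ring CH groups. It opens as soon as C10 is attached.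
- Forward order: both six-membered rings are bought. The temporary three-membered ring is made by dibromocarbene addition and elimination, then extended by two Wittig reactions. The diol half is grown to a C15 phosphonium salt and joined to it (C26). The C14 iodide is added last, and that step also consumes the helper ring.
- Stereochemistry: C3 (R) comes from (4R,6R)-actinol. C6' comes from Sharpless epoxidation and C5' from invertive hydrolysis of that epoxide (trans-5'R,6'R). 9E comes from syn-methylalumination, and the other E-alkenes from stabilised-ylide, HWE or Wittig steps and the key step.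

Key step: step 21

Assumption: (4R,6R)-actinol is taken as a purchasable single enantiomer.

**Step 1**
Reactants: 1 (4R,6R)-4-hydroxy-2,2,6-trimethylcyclohexan-1-one (actinol)
Product: 2 (4R,6R)-4-[(tert-butyldimethylsilyl)oxy]-2,2,6-trimethylcyclohexan-1-one
Conditions: TBSCl, imidazole, DMF, rt
Reagents that add atoms: tert-butyldimethylsilyl chloride, CC(C)(C)[Si](C)(C)Cl
Why: Standard silyl ether formation masks the C3 hydroxyl for the strong-base step and touches no stereocentre.

**Step 2**
Reactants: 2 silyl ether of actinol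
Product: 4 (4R)-4-[(tert-butyldimethylsilyl)oxy]-2,6,6-trimethylcyclohex-1-en-1-yl trifluoromethanesulfonate, via lithium enolate 3 (not isolated)
Conditions: LDA, THF, −78→0 °C; PhNTf2, −78 °C→rt
Reagents that add atoms: N-phenylbis(trifluoromethanesulfonimide), O=S(=O)(N(c1ccccc1)S(=O)(=O)C(F)(F)F)C(F)(F)F
Why: Enol triflate synthesis; the other α-carbon is quaternary, so only one enolate can form, the methyl-bearing stereocentre becomes sp2 and C3 (R) is kept.

**Step 3**
Reactants: 4 enol triflate; 5 1,4-bis(trimethylsilyl)buta-1,3-diyne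
Product: 8 tert-butyldimethyl({(1R)-3,5,5-trimethyl-4-[4-(trimethylsilyl)buta-1,3-diyn-1-yl]cyclohex-3-en-1-yl}oxy)silane, via lithium diynide 6 (not isolated), via zinc diynide 7 (not isolated)
Conditions: 5, MeLi·LiBr, THF, 0 °C→rt; ZnBr2, 0 °C; then 4, Pd(PPh3)4 (5 mol %), rt→50 °C
Reagents that add atoms: none
Why: Selective mono-desilylation, transmetalation to zinc and Negishi alkynylation of an alkenyl triflate should form C6–C7 and install C7–C10 in one flask.

**Step 4**
Reactants: 8 doubly silylated diyne
Product: 9 (1R)-4-(buta-1,3-diyn-1-yl)-3,5,5-trimethylcyclohex-3-en-1-ol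
Conditions: TBAF/AcOH (1:1, 3 equiv), THF, 0 °C→rt
Reagents that add atoms: none
Why: Fluoride cleaves both the C(sp)–SiMe3 and the O–TBS bond, and the acetic acid buffer protects the base-sensitive terminal diyne.

**Step 5**
Reactants: 9 terminal diyne alcohol
Product: 11 (1R)-4-[(3E)-4-iodo-3-methylbut-3-en-1-yn-1-yl]-3,5,5-trimethylcyclohex-3-en-1-ol, via alkenylalane 10 (not isolated)
Conditions: Me3Al (3.5 equiv), Cp2ZrCl2 (0.25 equiv), CH2Cl2, 0 °C→rt; I2, THF, −30 °C
Reagents that add atoms: trimethylaluminium, C[Al](C)C; iodine, II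
Why: Negishi Zr-catalysed methylalumination adds CH3 and Al syn across the terminal alkyne only (the hindered C7≡C8 alkyne is inert, the OH rides as its aluminium alkoxide), and iodinolysis with retention fixes 9E.

**Step 6**
Reactants: 12 2-methylallylmagnesium chloride; 13 triethyl orthoformate
Product: 14 4,4-diethoxy-2-methylbut-1-ene
Conditions: THF, reflux
Reagents that add atoms: none
Why: The Bodroux–Chichibabin aldehyde synthesis gives the masked C15 aldehyde next to the future C13/C14 unit.

**Step 7**
Reactants: 14 unsaturated acetal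
Product: 15 1,1-dibromo-2-(2,2-diethoxyethyl)-2-methylcyclopropane (racemic)
Conditions: CHBr3, 50 % aq NaOH, BnEt3NCl, CH2Cl2, 0 °C→rt
Reagents that add atoms: bromoform, BrC(Br)Br
Why: Phase-transfer (Makosza) dibromocarbene addition to an electron-rich 1,1-disubstituted alkene builds the helper ring, and the acetal is base-stable.

**Step 8**
Reactants: 15 gem-dibromocyclopropane
Product: 16 1-bromo-2-(2,2-diethoxyethyl)-2-methylcyclopropane (racemic cis/trans mixture)
Conditions: EtMgBr (1.3 equiv), Ti(OiPr)4 (5 mol %), Et2O, rt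
Reagents that add atoms: none
Why: Titanium-catalysed hydrodebromination with a Grignard reagent stops cleanly at the monobromide, and both diastereomers serve in the next step.

**Step 9**
Reactants: 16 bromocyclopropane
Product: 17 3-(2,2-diethoxyethyl)-3-methylcycloprop-1-ene (achiral)
Conditions: t-BuOK, DMSO, rt
Reagents that add atoms: none
Why: This is a 1,2-dehydrobromination to a 3,3-dialkylcyclopropene, and the quaternary ring carbon blocks isomerisation to a methylenecyclopropane.

**Step 10**
Reactants: 17 cyclopropenyl acetal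
Product: 18 (1-methylcycloprop-2-en-1-yl)acetaldehyde
Conditions: 10 % aq oxalic acid on SiO2, CH2Cl2, rt
Reagents that add atoms: water, O
Why: Mild heterogeneous acetal hydrolysis releases the aldehyde without protonating the strained alkene; the volatile product is used directly.

**Step 11**
Reactants: 18 cyclopropenyl acetaldehyde; 19 (triphenylphosphoranylidene)acetaldehyde
Product: 20 (2E)-4-(1-methylcycloprop-2-en-1-yl)but-2-enal
Conditions: benzene, 50 °C, 1.0 equiv of 19
Reagents that add atoms: none
Why: The Wittig reaction of a stabilised ylide should give the E-alkene C15=C15'.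

**Step 12**
Reactants: 20 enal; 21 2-(triphenylphosphoranylidene)propanal
Product: 22 (2E,4E)-2-methyl-6-(1-methylcycloprop-2-en-1-yl)hexa-2,4-dienal
Conditions: toluene, 80 °C
Reagents that add atoms: none
Why: The Wittig reaction of a stabilised, α-branched ylide should set E-C13'=C14', and a 3,3-dialkylcyclopropene tolerates this temperature.

**Step 13**
Reactants: 23 β-cyclocitral
Product: 24 (2,6,6-trimethylcyclohex-1-en-1-yl)methanol (β-cyclogeraniol)
Conditions: NaBH4, MeOH, 0 °C
Reagents that add atoms: none
Why: Borohydride 1,2-reduction of the hindered enal gives the allylic alcohol needed for directed epoxidation.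

**Step 14**
Reactants: 24 β-cyclogeraniol
Product: 25 [(1S,6S)-2,2,6-trimethyl-7-oxabicyclo[4.1.0]heptan-1-yl]methanol
Conditions: Ti(OiPr)4 (10 mol %), L-(+)-DET (12 mol %), t-BuOOH, 4 Å MS, CH2Cl2, −20 °C
Reagents that add atoms: tert-butyl hydroperoxide, CC(C)(C)OO
Why: In the Sharpless asymmetric epoxidation, L-(+)-tartrate delivers oxygen in the same sense that gives (2S)-epoxides from simple primary allylic alcohols, which fixes the C6'–O bond and places the C5'–O bond for later inversion.

**Step 15**
Reactants: 25 epoxy alcohol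
Product: 26 (1R,6S)-2,2,6-trimethyl-7-oxabicyclo[4.1.0]heptane-1-carbaldehyde
Conditions: TPAP (5 mol %), NMO, 4 Å MS, CH2Cl2, rt
Reagents that add atoms: none
Why: Ley–Griffith oxidation is neutral, so the epoxide survives, and the aldehyde is not enolisable.

**Step 16**
Reactants: 26 epoxy aldehyde; 27 triethyl (E)-3-methyl-4-phosphonocrotonate
Product: 29 ethyl (2E,4E)-3-methyl-5-[(1R,6S)-2,2,6-trimethyl-7-oxabicyclo[4.1.0]heptan-1-yl]penta-2,4-dienoate, via phosphonate anion 28 (not isolated)
Conditions: 27, n-BuLi, THF–DMPU, −78 °C; then 26, −78→0 °C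
Reagents that add atoms: none
Why: Horner–Wadsworth–Emmons olefination should give E-C7'=C8' and carry E-C9'=C10' in from the reagent.

**Step 17**
Reactants: 29 epoxy dienoate
Product: 30 ethyl (2E,4E)-5-[(1R,2R)-1,2-dihydroxy-2,6,6-trimethylcyclohexyl]-3-methylpenta-2,4-dienoate
Conditions: 5 % aq HClO4, THF, 0 °C→rt
Reagents that add atoms: water, O
Why: In this acid-catalysed anti (Fürst–Plattner) epoxide hydrolysis, water should attack C5' with inversion because C6' is neopentyl and its cation would be conjugated to the electron-poor dienoate, so C6'–O is retained and the trans-(5'R,6'R)-diol results.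

**Step 18**
Reactants: 30 dihydroxy dienoate
Product: 31 (1R,2R)-1-[(1E,3E)-5-hydroxy-3-methylpenta-1,3-dien-1-yl]-2,6,6-trimethylcyclohexane-1,2-diol
Conditions: DIBAL-H (5 equiv), CH2Cl2, −78 °C; Rochelle salt
Reagents that add atoms: none
Why: DIBAL-H reduces the conjugated ester to the allylic alcohol while the tertiary hydroxyls sit as aluminium alkoxides.

**Step 19**
Reactants: 31 triol
Product: 33 {(2E,4E)-5-[(1R,2R)-1,2-dihydroxy-2,6,6-trimethylcyclohexyl]-3-methylpenta-2,4-dien-1-yl}triphenylphosphonium bromide, via allylic bromide 32 (not isolated)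
Conditions: CBr4 (1.1 equiv), PPh3 (2.3 equiv), CH2Cl2, 0 °C→rt
Reagents that add atoms: carbon tetrabromide, BrC(Br)(Br)Br; triphenylphosphine, c1ccccc1P(c1ccccc1)c1ccccc1
Why: Appel bromination touches only the primary allylic alcohol, and in-flask quaternisation of PPh3 avoids the acid that would ionise the tertiary allylic C6'–OH.

**Step 20**
Reactants: 33 C15 phosphonium bromide; 22 C11 dienal
Product: 35 (1R,2R)-1-[(1E,3E,5E,7E,9E)-3,7-dimethyl-11-(1-methylcycloprop-2-en-1-yl)undeca-1,3,5,7,9-pentaen-1-yl]-2,6,6-trimethylcyclohexane-1,2-diol, via phosphorus ylide 34 (not isolated)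
Conditions: 1,2-epoxybutane (excess), EtOH, 60 °C, Ar, dark; chromatography
Reagents that add atoms: none
Why: Wittig olefination under epoxide-mediated, essentially neutral ylide generation tolerates the free diol and the acidic C14–H2 of 22, and it should favour the unhindered E-C11'=C12' isomer.

**Step 21**
Reactants: 35 C26 cyclopropenyl pentaene diol; 11 C14 iodo-enyne
Product: 38 target, (3R,5'R,6'R)-7,8-didehydro-5',6'-dihydro-β,β-carotene-3,5',6'-triol, via alkenylpalladium iodide 36 (not isolated), via allylpalladium cation 37 (not isolated)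
Conditions: Pd2(dba)3·CHCl3 (2.5 mol %), P(2-furyl)3 (10 mol %), Ag2CO3 (0.6 equiv), THF–DMF, 25→40 °C, Ar, dark
Reagents that add atoms: none
Why: Proposed new method: Pd(0) inserts into the C10–I bond of 11 with retention to give 36, Ag2CO3 removes iodide, and the cationic alkenyl-Pd(II) is captured by the strained C11=C12 bond of 35 (about 54 kcal/mol of ring strain), either by syn-carbopalladation followed by scission of the C11–C13 σ bond or by electrophilic opening to a Pd vinylcarbene followed by 1,1-migratory insertion of the C10 alkenyl group, both paths forming C10–C11 and converging on the η3-allyl complex 37 (C11–C12–C13). Carbonate then removes the doubly allylic C14–H (or syn β-hydride elimination occurs from the σ-C13 form), which creates C11=C12 and C13=C14, links the dienyne to the pentaene and returns Pd(0). The closest known reaction types are Heck-type carbopalladation/ring-opening/β-hydride-elimination cascades of methylenecyclopropanes and bicyclopropylidene, the Pd-catalysed opening of 3,3-dialkylcyclopropenes to π-allylpalladium species, Pd-carbene migratory-insertion couplings of alkenyl halides that end in 1,3-dienes, and the diene-forming elimination of π-allylpalladium complexes. No ring is closed (the three-membered ring is opened) and no sp3 stereocentre is created, the transient C13 centre of 37 being destroyed; E at C11=C12 follows from the syn position of the C10 substituent on the η3-allyl unit, and E at C13=C14 from a planar, A1,3-minimised, product-like elimination that places C15 anti to C12. The step needs chemoselectivity for the cyclopropene over the seven other C=C bonds and the C7≡C8 alkyne (secured by strain and by steric shielding of the alkyne), has no regiochemical issue at the ring because C11 and C12 are enantiotopic CH groups of a Cs-symmetric cyclopropene, needs proton loss from C14 and not from the 13- or 9-methyl groups (secured by the bis-allylic acidity of C14–H and the full conjugation gained), and needs retention of 9E (secured by stereoretentive oxidative addition, iodide scavenging, darkness and ≤40 °C). Premature isomerisation of 35 to the terminal C11H2=C12H diene would not be fatal, since that polyene is a Heck acceptor at C11 under the same conditions.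

**Compound list**
1 | (4R,6R)-4-hydroxy-2,2,6-trimethylcyclohexan-1-one | O=C1C(C)(C)C[C@H](O)C[C@H]1C | starting material
2 | (4R,6R)-4-[(tert-butyldimethylsilyl)oxy]-2,2,6-trimethylcyclohexan-1-one | O=C1C(C)(C)C[C@H](O[Si](C)(C)C(C)(C)C)C[C@H]1C | intermediate
3 | lithium enolate of 2 | CC1=C(O[Li])C(C)(C)C[C@H](O[Si](C)(C)C(C)(C)C)C1 | intermediate
4 | (4R)-4-[(tert-butyldimethylsilyl)oxy]-2,6,6-trimethylcyclohex-1-en-1-yl triflate | CC1=C(OS(=O)(=O)C(F)(F)F)C(C)(C)C[C@H](O[Si](C)(C)C(C)(C)C)C1 | intermediate
5 | 1,4-bis(trimethylsilyl)buta-1,3-diyne | C[Si](C)(C)C#CC#C[Si](C)(C)C | starting material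
6 | lithium 4-(trimethylsilyl)buta-1,3-diynide | [Li]C#CC#C[Si](C)(C)C | intermediate
7 | bromo[4-(trimethylsilyl)buta-1,3-diynyl]zinc | Br[Zn]C#CC#C[Si](C)(C)C | intermediate
8 | (1R)-TBS ether of 3,5,5-trimethyl-4-[4-(trimethylsilyl)buta-1,3-diynyl]cyclohex-3-en-1-ol | CC1=C(C#CC#C[Si](C)(C)C)C(C)(C)C[C@H](O[Si](C)(C)C(C)(C)C)C1 | intermediate
9 | (1R)-4-(buta-1,3-diyn-1-yl)-3,5,5-trimethylcyclohex-3-en-1-ol | CC1=C(C#CC#C)C(C)(C)C[C@H](O)C1 | intermediate
10 | (E)-alkenyl(dimethyl)alane, O-dimethylaluminium alkoxide | CC1=C(C#C/C(C)=C/[Al](C)C)C(C)(C)C[C@H](O[Al](C)C)C1 | intermediate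
11 | (1R)-4-[(3E)-4-iodo-3-methylbut-3-en-1-yn-1-yl]-3,5,5-trimethylcyclohex-3-en-1-ol | CC1=C(C#C/C(C)=C/I)C(C)(C)C[C@H](O)C1 | intermediate
12 | 2-methylallylmagnesium chloride | C=C(C)C[Mg]Cl | starting material
13 | triethyl orthoformate | CCOC(OCC)OCC | starting material
14 | 4,4-diethoxy-2-methylbut-1-ene | C=C(C)CC(OCC)OCC | intermediate
15 | 1,1-dibromo-2-(2,2-diethoxyethyl)-2-methylcyclopropane (racemic) | CCOC(CC1(C)CC1(Br)Br)OCC | intermediate
16 | 1-bromo-2-(2,2-diethoxyethyl)-2-methylcyclopropane (racemic, cis/trans) | CCOC(CC1(C)CC1Br)OCC | intermediate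
17 | 3-(2,2-diethoxyethyl)-3-methylcycloprop-1-ene | CCOC(CC1(C)C=C1)OCC | intermediate
18 | (1-methylcycloprop-2-en-1-yl)acetaldehyde | O=CCC1(C)C=C1 | intermediate
19 | (triphenylphosphoranylidene)acetaldehyde | O=CC=P(c1ccccc1)(c1ccccc1)c1ccccc1 | starting material
20 | (2E)-4-(1-methylcycloprop-2-en-1-yl)but-2-enal | O=C/C=C/CC1(C)C=C1 | intermediate
21 | 2-(triphenylphosphoranylidene)propanal | CC(C=O)=P(c1ccccc1)(c1ccccc1)c1ccccc1 | starting material
22 | (2E,4E)-2-methyl-6-(1-methylcycloprop-2-en-1-yl)hexa-2,4-dienal | O=C/C(C)=C/C=C/CC1(C)C=C1 | intermediate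
23 | β-cyclocitral | CC1=C(C=O)C(C)(C)CCC1 | starting material
24 | β-cyclogeraniol | CC1=C(CO)C(C)(C)CCC1 | intermediate
25 | [(1S,6S)-2,2,6-trimethyl-7-oxabicyclo[4.1.0]heptan-1-yl]methanol | OC[C@]12O[C@@]1(C)CCCC2(C)C | intermediate
26 | (1R,6S)-2,2,6-trimethyl-7-oxabicyclo[4.1.0]heptane-1-carbaldehyde | O=C[C@]12O[C@@]1(C)CCCC2(C)C | intermediate
27 | triethyl (E)-3-methyl-4-phosphonocrotonate | CCOC(=O)/C=C(C)/CP(=O)(OCC)OCC | starting material
28 | lithium salt of the carbanion of 27 | CCOC(=O)/C=C(C)/[CH-]P(=O)(OCC)OCC.[Li+] | intermediate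
29 | ethyl (2E,4E)-3-methyl-5-[(1R,6S)-2,2,6-trimethyl-7-oxabicyclo[4.1.0]heptan-1-yl]penta-2,4-dienoate | CCOC(=O)/C=C(C)/C=C/[C@]12O[C@@]1(C)CCCC2(C)C | intermediate
30 | ethyl (2E,4E)-5-[(1R,2R)-1,2-dihydroxy-2,6,6-trimethylcyclohexyl]-3-methylpenta-2,4-dienoate | CCOC(=O)/C=C(C)/C=C/[C@@]1(O)C(C)(C)CCC[C@@]1(C)O | intermediate
31 | (1R,2R)-1-[(1E,3E)-5-hydroxy-3-methylpenta-1,3-dien-1-yl]-2,6,6-trimethylcyclohexane-1,2-diol | OC/C=C(C)/C=C/[C@@]1(O)C(C)(C)CCC[C@@]1(C)O | intermediate
32 | (1R,2R)-1-[(1E,3E)-5-bromo-3-methylpenta-1,3-dien-1-yl]-2,6,6-trimethylcyclohexane-1,2-diol | BrC/C=C(C)/C=C/[C@@]1(O)C(C)(C)CCC[C@@]1(C)O | intermediate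
33 | C15 triphenylphosphonium bromide of 32 | [Br-].c1ccccc1[P+](c1ccccc1)(c1ccccc1)C/C=C(C)/C=C/[C@@]1(O)C(C)(C)CCC[C@@]1(C)O | intermediate
34 | ylide of 33 | c1ccccc1P(c1ccccc1)(c1ccccc1)=C/C=C(C)/C=C/[C@@]1(O)C(C)(C)CCC[C@@]1(C)O | intermediate
35 | (1R,2R)-1-[(1E,3E,5E,7E,9E)-3,7-dimethyl-11-(1-methylcycloprop-2-en-1-yl)undeca-1,3,5,7,9-pentaen-1-yl]-2,6,6-trimethylcyclohexane-1,2-diol | CC1(C/C=C/C=C(C)/C=C/C=C(C)/C=C/[C@@]2(O)C(C)(C)CCC[C@@]2(C)O)C=C1 | intermediate
36 | (E)-alkenylpalladium(II) iodide from 11 (phosphines omitted) | CC1=C(C#C/C(C)=C/[Pd]I)C(C)(C)C[C@H](O)C1 | intermediate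
37 | η3-allylpalladium cation over C11–C13, drawn in its σ-C13 form (phosphines omitted) | CC1=C(C#C/C(C)=C/C=C/C(C)([Pd+])C/C=C/C=C(C)/C=C/C=C(C)/C=C/[C@@]2(O)C(C)(C)CCC[C@@]2(C)O)C(C)(C)C[C@H](O)C1 | intermediate
38 | (3R,5'R,6'R)-7,8-didehydro-5',6'-dihydro-β,β-carotene-3,5',6'-triol (CNP0289733.1) | CC1=C(C#C/C(C)=C/C=C/C(C)=C/C=C/C=C(C)/C=C/C=C(C)/C=C/[C@@]2(O)C(C)(C)CCC[C@@]2(C)O)C(C)(C)C[C@H](O)C1 | target

**Total step count:** 21.
**Longest linear sequence:** 9 steps (steps 13–21; the branch of steps 6–12, 20 and 21 is equally long).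

**Steps most likely to fail**

1. **Step 21.**
   - What may go wrong: the cyclopropene may be alkenylated at C–H with the ring retained, or be oligomerised by Pd(0). The allyl complex may lose a proton from the 13-methyl group. η3–η1–η3 slippage towards C9 may erode the 9E or 13E geometry.
   - Fallback: it sets out from 33 and 11 and returns at 38, using only known couplings. Salt 33 is condensed (1,2-epoxybutane, EtOH) with an excess of commercial (2E,4E,6E)-2,7-dimethylocta-2,4,6-trienedial. This gives (2E,4E,6E,8E,10E,12E)-13-[(1R,2R)-1,2-dihydroxy-2,6,6-trimethylcyclohexyl]-2,7,11-trimethyltrideca-2,4,6,8,10,12-hexaenal F1. Takai–Utimoto boryl-olefination (Cl2CHBpin, CrCl2, LiI, THF) adds C11 and gives the all-E heptaenyl pinacolboronate F2. Suzuki–Miyaura coupling of F2 with 11 (Pd(PPh3)4, aq K3PO4, THF, rt, dark) forms the same C10–C11 bond with retention on both partners.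

2. **Step 17.**
   - What may go wrong: ionisation at C6' instead of attack at C5' would cause loss of stereochemical fidelity. It could also lead to capture of C8' by the C5' oxygen (furanoid rearrangement) or to proton loss giving allylic alcohols.
   - Fallback: it sets out from 25 and returns at 30. The ring is opened before any unsaturation is attached. Aqueous HClO4 in THF converts 25 into (1S,2R)-1-(hydroxymethyl)-2,6,6-trimethylcyclohexane-1,2-diol F3, by attack at the carbon remote from the electron-withdrawing CH2OH with inversion. TEMPO/PhI(OAc)2 then oxidises only the primary alcohol to (1R,2R)-1,2-dihydroxy-2,6,6-trimethylcyclohexane-1-carbaldehyde F4. The HWE reaction of step 16 with 27 then delivers 30 directly.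

3. **Step 20.**
   - What may go wrong: E/Z selectivity at C11'=C12' may be poor, and iodine- or Pd(II)-catalysed isomerisation is barred by the cyclopropene. Deconjugation of 22 through its acidic C14–H2 is also possible.
   - Fallback: it sets out from 31 and returns at 35. Bromide 32 is isolated (CBr4, 1.05 equiv PPh3). A Michaelis–Becker reaction with sodium diethyl phosphite converts it into diethyl {(2E,4E)-5-[(1R,2R)-1,2-dihydroxy-2,6,6-trimethylcyclohexyl]-3-methylpenta-2,4-dien-1-yl}phosphonate F5. The pre-formed anion of F5 (KOt-Bu, 3 equiv, THF, −78 °C) is then combined with 22 in an E-selective Horner–Wadsworth–Emmons reaction.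

**Further compounds**
F1 | step 21 | (2E,4E,6E,8E,10E,12E)-13-[(1R,2R)-1,2-dihydroxy-2,6,6-trimethylcyclohexyl]-2,7,11-trimethyltrideca-2,4,6,8,10,12-hexaenal | O=C/C(C)=C/C=C/C=C(C)/C=C/C=C(C)/C=C/[C@@]1(O)C(C)(C)CCC[C@@]1(C)O
F2 | step 21 | all-E C26 heptaenyl pinacolboronate | CC1(C)OB(/C=C/C(C)=C/C=C/C=C(C)/C=C/C=C(C)/C=C/[C@@]2(O)C(C)(C)CCC[C@@]2(C)O)OC1(C)C
F3 | step 17 | (1S,2R)-1-(hydroxymethyl)-2,6,6-trimethylcyclohexane-1,2-diol | OC[C@@]1(O)C(C)(C)CCC[C@@]1(C)O
F4 | step 17 | (1R,2R)-1,2-dihydroxy-2,6,6-trimethylcyclohexane-1-carbaldehyde | O=C[C@@]1(O)C(C)(C)CCC[C@@]1(C)O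
F5 | step 20 | diethyl {(2E,4E)-5-[(1R,2R)-1,2-dihydroxy-2,6,6-trimethylcyclohexyl]-3-methylpenta-2,4-dien-1-yl}phosphonate | CCOP(=O)(C/C=C(C)/C=C/[C@@]1(O)C(C)(C)CCC[C@@]1(C)O)OCC
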